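**Plan**

1. Ring names: A is the aromatic ring, B the pyran ring, C the cyclohexadienone, numbered C1 (carbonyl), C2 (acetyl), C3, C4 (quaternary), C5, C6 (carries the CH2 bridge).
2. Retrosynthesis: after removal of the two phenol protecting groups and of the acetyl group at C2, ring C is cut at C2–C3 and C5–C6. This is open because C4 lies between the carbonyl-level carbons C3 and C5 (a 2,2-disubstituted malonyl unit), while C2–C1–C6 is a three-carbon ketone unit whose C6 already carries the CH2 link to C8 of ring A.
3. The resulting 8-(3-oxobutyl)chromene is cut at C8–CH2 (but-3-en-2-one), at the O–C and C–C bonds of ring B (propargyl ether) and at the butanoyl group; the malonyl half-ester chloride is cut at C4–CH2 (geranyl bromide).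
4. Forward: ring A is acylated, ring B is closed, the oxobutyl chain and two methoxymethyl ethers are put on; ring C is closed in step 13, then acetylated at C2, and the phenols are freed last.
5. Stereochemistry: the only stereocentre, C4, comes from esterase desymmetrisation of the prochiral malonate, followed by an exchange of the roles of its two carboxyl carbons; it has no α-hydrogen and no bond to it is broken afterwards.

Key step: step 13

Assumption: pig liver esterase is taken to hydrolyse diester 13 to the (R)-half-ester 14, the sense expected for 2-methylmalonates carrying a long lipophilic 2-alkyl chain; the route is laid out for this outcome, and the sense and enantiomeric purity of 14 are to be checked before it is carried on.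

**Route**

Step 1
Reactants: 1 phloroglucinol
Product: 2 1-(2,4,6-trihydroxyphenyl)butan-1-one
Conditions: butanoyl chloride (1.1 equiv), AlCl3 (3.5 equiv), PhNO2, rt → 60 °C; aq. HCl
Reagents that add atoms: butanoyl chloride, CCCC(Cl)=O
Why: Friedel–Crafts C-acylation of the very electron-rich triol, in which the chelated ketone that forms deactivates the ring toward a second acylation.

Step 2
Reactants: 2 1-(2,4,6-trihydroxyphenyl)butan-1-one
Product: 3 1-[2,6-dihydroxy-4-(2-methylbut-3-yn-2-yloxy)phenyl]butan-1-one
Conditions: 3-chloro-3-methylbut-1-yne (1.1 equiv), DBU (1.2 equiv), CuCl2·2H2O (1 mol%), MeCN, −5 → 0 °C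
Reagents that add atoms: 3-chloro-3-methylbut-1-yne, CC(C)(Cl)C#C
Why: Copper-catalysed O-alkylation of a phenol by a tertiary propargylic chloride (Williamson-type etherification), which should take place at the 4-hydroxyl because it is the most acidic one and the only one not hydrogen-bonded to the ketone.

Step 3
Reactants: 3 1-[2,6-dihydroxy-4-(2-methylbut-3-yn-2-yloxy)phenyl]butan-1-one
Product: 4 2-butanoyl-5-(2-methylbut-3-yn-2-yloxy)-1,3-phenylene diacetate
Conditions: Ac2O (3 equiv), pyridine, DMAP (cat.), CH2Cl2, rt
Reagents that add atoms: acetic anhydride, CC(=O)OC(C)=O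
Why: DMAP-catalysed O-acetylation, which blocks both ortho hydroxyls so that in the next step only the ether oxygen can become the ring B oxygen.

Step 4
Reactants: 4 2-butanoyl-5-(2-methylbut-3-yn-2-yloxy)-1,3-phenylene diacetate
Product: 6 6-butanoyl-2,2-dimethyl-2H-chromene-5,7-diyl diacetate, via ortho-allenyl phenol 5 (not isolated)
Conditions: o-xylene, 140 °C
Reagents that add atoms: none
Why: Aromatic propargyl Claisen rearrangement gives allenyl phenol 5, whose 1,5-hydrogen shift and oxa-6π electrocyclisation close ring B; the two positions ortho to the ether are equivalent and the only free hydroxyl beside the allene is the former ether oxygen, so a single 2H-chromene with its oxygen para to the butanoyl group should result.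

Step 5
Reactants: 6 6-butanoyl-2,2-dimethyl-2H-chromene-5,7-diyl diacetate; 7 but-3-en-2-one
Product: 9 4-(6-butanoyl-5,7-dihydroxy-2,2-dimethyl-2H-chromen-8-yl)butan-2-one, via chromene diol 8 (not isolated)
Conditions: NaOMe (2.2 equiv), MeOH (degassed), 0 °C; then 7 (1.3 equiv), 0 °C → rt; 1 M HCl
Reagents that add atoms: none
Why: Methoxide first removes the two aryl acetates by transesterification, and the phloroglucinol-type phenoxide of 8 then undergoes a Michael addition through carbon at C8, the only unsubstituted ring carbon, with the protic solvent and the reversibility of O-addition favouring the C-adduct.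

Step 6
Reactants: 9 4-(6-butanoyl-5,7-dihydroxy-2,2-dimethyl-2H-chromen-8-yl)butan-2-one
Product: 10 4-[6-butanoyl-5,7-bis(methoxymethoxy)-2,2-dimethyl-2H-chromen-8-yl]butan-2-one
Conditions: NaH (2.3 equiv), MeOCH2Cl (2.6 equiv), DMF, 0 °C
Reagents that add atoms: chloromethyl methyl ether, COCCl
Why: Williamson-type acetalisation of the two phenoxides, which form far more readily than either ketone enolate, so that a small excess of NaH over two equivalents should leave the ketones untouched.

Step 7
Reactants: 11 dimethyl 2-methylpropanedioate; 12 geranyl bromide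
Product: 13 dimethyl 2-[(2E)-3,7-dimethylocta-2,6-dien-1-yl]-2-methylpropanedioate
Conditions: NaH (1.05 equiv), THF, 0 °C; then 12, 0 °C → rt
Reagents that add atoms: none
Why: Malonate alkylation (SN2) of the sodium enolate at the primary allylic bromide, which keeps the E double bond and creates the prochiral quaternary carbon.

Step 8
Reactants: 13 dimethyl 2-[(2E)-3,7-dimethylocta-2,6-dien-1-yl]-2-methylpropanedioate
Product: 14 (2R,4E)-2-(methoxycarbonyl)-2,5,9-trimethyldeca-4,8-dienoic acid
Conditions: pig liver esterase, phosphate buffer pH 7.5 / DMSO (about 5:1), 25 °C, pH-stat with 1 M NaOH; then HCl to pH 2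
Reagents that add atoms: water, O
Why: Enzymatic desymmetrisation in which the esterase hydrolyses one of the two enantiotopic methyl esters and thereby sets the quaternary stereocentre (taken as R, see the assumption), a co-solvent being needed for the lipophilic substrate.

Step 9
Reactants: 14 (2R,4E)-2-(methoxycarbonyl)-2,5,9-trimethyldeca-4,8-dienoic acid
Product: 15 (2S,4E)-2-(hydroxymethyl)-2,5,9-trimethyldeca-4,8-dienoic acid
Conditions: LiOH (1.0 equiv), MeOH, evaporate; LiBH4 (2.5 equiv), THF, 0 → 55 °C; 1 M HCl
Reagents that add atoms: none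
Why: Chemoselective hydride reduction of the ester beside the lithium carboxylate (LiBH4 reduces esters but not carboxylate salts or isolated alkenes); no bond to the stereocentre is touched, and the descriptor becomes S only because the priorities change.

Step 10
Reactants: 15 (2S,4E)-2-(hydroxymethyl)-2,5,9-trimethyldeca-4,8-dienoic acid
Product: 16 methyl (2S,4E)-2-(hydroxymethyl)-2,5,9-trimethyldeca-4,8-dienoate
Conditions: MeI (1.5 equiv), K2CO3 (1.2 equiv), DMF, rt
Reagents that add atoms: iodomethane, CI
Why: SN2 O-alkylation of the carboxylate by iodomethane, the neopentyl-type alcohol not being deprotonated by carbonate and therefore staying free.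

Step 11
Reactants: 16 methyl (2S,4E)-2-(hydroxymethyl)-2,5,9-trimethyldeca-4,8-dienoate
Product: 18 (2S,4E)-2-(methoxycarbonyl)-2,5,9-trimethyldeca-4,8-dienoic acid, via aldehyde ester 17 (not isolated)
Conditions: TEMPO (0.2 equiv), PhI(OAc)2 (2.4 equiv), MeCN/H2O 1:1, rt
Reagents that add atoms: water, O
Why: Nitroxyl-catalysed oxidation takes the primary alcohol through the non-enolisable aldehyde 17 and its hydrate to the acid without touching the trisubstituted alkenes, so that steps 9–11 together exchange the roles of the two carboxyl carbons and should deliver the S half-ester.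

Step 12
Reactants: 18 (2S,4E)-2-(methoxycarbonyl)-2,5,9-trimethyldeca-4,8-dienoic acid
Product: 19 methyl (2R,4E)-2-(chlorocarbonyl)-2,5,9-trimethyldeca-4,8-dienoate
Conditions: (COCl)2 (1.5 equiv), DMF (cat.), CH2Cl2, 0 °C → rt; evaporate, use crude
Reagents that add atoms: oxalyl chloride, O=C(Cl)C(Cl)=O
Why: Acid chloride formation through chloroiminium activation; the α-carbon is quaternary, so neither ketene formation nor racemisation is possible, and the descriptor becomes R only through the priority change.

Step 13
Reactants: 10 4-[6-butanoyl-5,7-bis(methoxymethoxy)-2,2-dimethyl-2H-chromen-8-yl]butan-2-one; 19 methyl (2R,4E)-2-(chlorocarbonyl)-2,5,9-trimethyldeca-4,8-dienoate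
Product: 21 (4S)-6-{[6-butanoyl-5,7-bis(methoxymethoxy)-2,2-dimethyl-2H-chromen-8-yl]methyl}-4-[(2E)-3,7-dimethylocta-2,6-dien-1-yl]-3,5-dihydroxy-4-methylcyclohexa-2,5-dien-1-one, via diketo ester 20 (not isolated)
Conditions: 10, LiN(SiMe3)2 (2.2 equiv), THF, −78 °C; 19 (1.1 equiv), −78 °C; then LiN(iPr)2 (3 equiv), −78 → 0 °C; aq. citric acid
Reagents that add atoms: none
Why: LiN(SiMe3)2 converts 10 into the kinetic lithium enolate of its methyl ketone (the butanoyl ketone is at most parked as a hindered enolate), whose terminal carbon attacks the acid chloride of 19 to form C2–C3 and give diketo ester 20 as its enolate; LiN(iPr)2 then generates the dianion, whose carbanion at the bridge-side methylene adds to the methyl ester and expels methoxide to form C5–C6. The closest known reaction type is the Claisen C-acylation of a ketone lithium enolate by an acid chloride followed by the Dieckmann-type closure of a 3,5-dioxo ester dianion, as in [3+3] syntheses of cyclohexane-1,3,5-triones from ketones and malonic acid derivatives. Ring C closes in a 6-(enolexo)-exo-trig mode. No stereocentre is created: C4 is carried in from 19, and because the chloride must react before the ester, the order of the two bond formations fixes which flank of C4 becomes C3 and which C5, so that the configuration of 19 is mapped onto ring C as the target requires. The step needs C- rather than O-acylation (lithium counter-ion in THF at −78 °C), reaction at the methyl and not at the butanoyl enolate (a terminal enolate carbon against one buried between the 2,6-bis(methoxymethoxy)aryl group and an ethyl group, with a neopentyl-type acid chloride as partner), attack on the chloride before the ester (large reactivity gap) and closure through carbon rather than oxygen (dianion, with the product held as its stable trione dianion).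

Step 14
Reactants: 21 (4S)-6-{[6-butanoyl-5,7-bis(methoxymethoxy)-2,2-dimethyl-2H-chromen-8-yl]methyl}-4-[(2E)-3,7-dimethylocta-2,6-dien-1-yl]-3,5-dihydroxy-4-methylcyclohexa-2,5-dien-1-one
Product: 23 (4R)-2-acetyl-6-{[6-butanoyl-5,7-bis(methoxymethoxy)-2,2-dimethyl-2H-chromen-8-yl]methyl}-4-[(2E)-3,7-dimethylocta-2,6-dien-1-yl]-3,5-dihydroxy-4-methylcyclohexa-2,5-dien-1-one, via ring C enol acetate 22 (not isolated)
Conditions: Ac2O (1.2 equiv), Et3N (2 equiv), DMAP (0.3 equiv), CH2Cl2, 0 °C → rt
Reagents that add atoms: acetic anhydride, CC(=O)OC(C)=O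
Why: O-Acetylation of the enolised trione gives enol acetate 22, and DMAP then mediates the known 1,3 O-to-C acyl shift of such enol esters to the 2-acyl trione, C2 being the only ring C carbon that still carries hydrogen between two carbonyls and ring A offering no free hydroxyl; C4 is untouched, and its descriptor becomes R only because the acetyl group raises the priority of the C3 branch.

Step 15
Reactants: 23 (4R)-2-acetyl-6-{[6-butanoyl-5,7-bis(methoxymethoxy)-2,2-dimethyl-2H-chromen-8-yl]methyl}-4-[(2E)-3,7-dimethylocta-2,6-dien-1-yl]-3,5-dihydroxy-4-methylcyclohexa-2,5-dien-1-one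
Product: 24 (4R)-2-acetyl-6-[(6-butanoyl-5,7-dihydroxy-2,2-dimethyl-2H-chromen-8-yl)methyl]-4-[(2E)-3,7-dimethylocta-2,6-dien-1-yl]-3,5-dihydroxy-4-methylcyclohexa-2,5-dien-1-one (CNP0203748.1)
Conditions: HCl (2 M) in MeOH, rt
Reagents that add atoms: none
Why: Acid-catalysed acetal exchange with methanol removes both methoxymethyl ethers, which are activated by the ortho butanoyl carbonyl, under conditions that should spare the geranyl and chromene double bonds; the quaternary centre cannot epimerise.

**Compound list**

1 | phloroglucinol | Oc1cc(O)cc(O)c1 | starting material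
2 | 1-(2,4,6-trihydroxyphenyl)butan-1-one | CCCC(=O)c1c(O)cc(O)cc1O | intermediate
3 | 1-[2,6-dihydroxy-4-(2-methylbut-3-yn-2-yloxy)phenyl]butan-1-one | CCCC(=O)c1c(O)cc(OC(C)(C)C#C)cc1O | intermediate
4 | 2-butanoyl-5-(2-methylbut-3-yn-2-yloxy)-1,3-phenylene diacetate | CCCC(=O)c1c(OC(C)=O)cc(OC(C)(C)C#C)cc1OC(C)=O | intermediate
5 | 2-butanoyl-5-hydroxy-4-(3-methylbuta-1,2-dien-1-yl)-1,3-phenylene diacetate (ortho-allenyl phenol) | CCCC(=O)c1c(OC(C)=O)cc(O)c(C=C=C(C)C)c1OC(C)=O | intermediate
6 | 6-butanoyl-2,2-dimethyl-2H-chromene-5,7-diyl diacetate | CCCC(=O)c1c(OC(C)=O)cc2OC(C)(C)C=Cc2c1OC(C)=O | intermediate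
7 | but-3-en-2-one | CC(=O)C=C | starting material
8 | 1-(5,7-dihydroxy-2,2-dimethyl-2H-chromen-6-yl)butan-1-one (chromene diol) | CCCC(=O)c1c(O)cc2OC(C)(C)C=Cc2c1O | intermediate
9 | 4-(6-butanoyl-5,7-dihydroxy-2,2-dimethyl-2H-chromen-8-yl)butan-2-one | CCCC(=O)c1c(O)c2C=CC(C)(C)Oc2c(CCC(C)=O)c1O | intermediate
10 | 4-[6-butanoyl-5,7-bis(methoxymethoxy)-2,2-dimethyl-2H-chromen-8-yl]butan-2-one | CCCC(=O)c1c(OCOC)c2C=CC(C)(C)Oc2c(CCC(C)=O)c1OCOC | intermediate
11 | dimethyl 2-methylpropanedioate | COC(=O)C(C)C(=O)OC | starting material
12 | geranyl bromide, (2E)-1-bromo-3,7-dimethylocta-2,6-diene | BrC/C=C(\C)CCC=C(C)C | starting material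
13 | dimethyl 2-[(2E)-3,7-dimethylocta-2,6-dien-1-yl]-2-methylpropanedioate | COC(=O)C(C)(C/C=C(\C)CCC=C(C)C)C(=O)OC | intermediate
14 | (2R,4E)-2-(methoxycarbonyl)-2,5,9-trimethyldeca-4,8-dienoic acid | COC(=O)[C@](C)(C/C=C(\C)CCC=C(C)C)C(O)=O | intermediate
15 | (2S,4E)-2-(hydroxymethyl)-2,5,9-trimethyldeca-4,8-dienoic acid | OC[C@](C)(C/C=C(\C)CCC=C(C)C)C(O)=O | intermediate
16 | methyl (2S,4E)-2-(hydroxymethyl)-2,5,9-trimethyldeca-4,8-dienoate | OC[C@](C)(C/C=C(\C)CCC=C(C)C)C(=O)OC | intermediate
17 | methyl (2S,4E)-2-formyl-2,5,9-trimethyldeca-4,8-dienoate (aldehyde ester) | O=C[C@](C)(C/C=C(\C)CCC=C(C)C)C(=O)OC | intermediate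
18 | (2S,4E)-2-(methoxycarbonyl)-2,5,9-trimethyldeca-4,8-dienoic acid | OC(=O)[C@](C)(C/C=C(\C)CCC=C(C)C)C(=O)OC | intermediate
19 | methyl (2R,4E)-2-(chlorocarbonyl)-2,5,9-trimethyldeca-4,8-dienoate | COC(=O)[C@@](C)(C/C=C(\C)CCC=C(C)C)C(Cl)=O | intermediate
20 | methyl (2S,4E)-2-{5-[6-butanoyl-5,7-bis(methoxymethoxy)-2,2-dimethyl-2H-chromen-8-yl]-3-oxopentanoyl}-2,5,9-trimethyldeca-4,8-dienoate (diketo ester) | CCCC(=O)c1c(OCOC)c2C=CC(C)(C)Oc2c(CCC(=O)CC(=O)[C@](C)(C/C=C(\C)CCC=C(C)C)C(=O)OC)c1OCOC | intermediate
21 | (4S)-6-{[6-butanoyl-5,7-bis(methoxymethoxy)-2,2-dimethyl-2H-chromen-8-yl]methyl}-4-[(2E)-3,7-dimethylocta-2,6-dien-1-yl]-3,5-dihydroxy-4-methylcyclohexa-2,5-dien-1-one (ring C numbered as in the target; descriptor for the tautomer drawn; same spatial arrangement at C4 as in 24) | CCCC(=O)c1c(OCOC)c2C=CC(C)(C)Oc2c(CC2=C(O)[C@@](C)(C/C=C(\C)CCC=C(C)C)C(O)=CC2=O)c1OCOC | intermediate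
22 | enol acetate of 21 at the C3 oxygen of ring C, C4 unchanged | CCCC(=O)c1c(OCOC)c2C=CC(C)(C)Oc2c(CC2=C(O)[C@@](C)(C/C=C(\C)CCC=C(C)C)C(OC(C)=O)=CC2=O)c1OCOC | intermediate
23 | (4R)-2-acetyl-6-{[6-butanoyl-5,7-bis(methoxymethoxy)-2,2-dimethyl-2H-chromen-8-yl]methyl}-4-[(2E)-3,7-dimethylocta-2,6-dien-1-yl]-3,5-dihydroxy-4-methylcyclohexa-2,5-dien-1-one | CCCC(=O)c1c(OCOC)c2C=CC(C)(C)Oc2c(CC2=C(O)[C@@](C)(C/C=C(\C)CCC=C(C)C)C(O)=C(C(C)=O)C2=O)c1OCOC | intermediate
24 | (4R)-2-acetyl-6-[(6-butanoyl-5,7-dihydroxy-2,2-dimethyl-2H-chromen-8-yl)methyl]-4-[(2E)-3,7-dimethylocta-2,6-dien-1-yl]-3,5-dihydroxy-4-methylcyclohexa-2,5-dien-1-one (CNP0203748.1) | CCCC(=O)c1c(O)c2c(c(CC3=C(O)[C@@](C)(C/C=C(\C)CCC=C(C)C)C(O)=C(C(C)=O)C3=O)c1O)OC(C)(C)C=C2 | target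

**Step count and risks**

Total: 15 steps. Longest linear sequence: 9 steps (steps 1–6 or steps 7–12, followed by steps 13–15).

Steps most likely to fail:

Step 13. The enolate may be acylated on oxygen, or the butanoyl enolate may react in place of the methyl enolate, or the open diketo ester may lactonise through its enolate oxygen instead of closing through carbon. The fallback separates the two bond formations and makes the first one an aldol addition. Setting out from 16, oxidation with Dess–Martin periodinane is stopped at aldehyde ester 17, which is isolated. The lithium enolate of 10 (LiN(iPr)2, THF, −78 °C) adds to this non-enolisable aldehyde to give β-hydroxy ketone F1 as a mixture of carbinol epimers. A second Dess–Martin oxidation converges both epimers on diketo ester 20, which is now isolated and cyclised in a separate operation (NaH or LiN(iPr)2, THF, 0 °C) to 21, where the route is rejoined.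

Step 8. The esterase may discriminate the two enantiotopic ester groups poorly, or in the opposite sense. Setting out from 13, one ester is hydrolysed without an enzyme (KOH, 1.0 equiv, MeOH, rt) to the racemic half-ester F2. This is resolved by fractional crystallisation of its salt with 1-phenylethylamine, the S-acid salt F3 being collected (the amine enantiomer that makes this diastereomer the less soluble one is chosen by trial). Acidification returns 18 directly, so that steps 9–11 fall away and the route is rejoined at 18. If the enzyme merely shows the opposite preference, its product is 18 itself and the same shortcut applies.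

Step 2. Alkylation may not stop at the 4-oxygen (C-alkylation of the phloroglucinol ring, or reaction at several hydroxyls). Setting out from 2, ring B is instead built in one operation by condensation with 3-methylbut-2-enal (ethylenediammonium diacetate cat., toluene, reflux; Knoevenagel condensation followed by oxa-6π electrocyclisation). This should give chromene diol 8 as an isolated compound, which has to be separated from its 8-butanoyl regioisomer. The route is rejoined at 8, which enters the Michael addition of step 5 with one equivalent of NaOMe. This fallback makes no new compound (F0).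

**Further compounds**

F1 | step 13 | methyl (2S,4E)-2-{5-[6-butanoyl-5,7-bis(methoxymethoxy)-2,2-dimethyl-2H-chromen-8-yl]-1-hydroxy-3-oxopentyl}-2,5,9-trimethyldeca-4,8-dienoate (β-hydroxy ketone, both carbinol epimers) | CCCC(=O)c1c(OCOC)c2C=CC(C)(C)Oc2c(CCC(=O)CC(O)[C@](C)(C/C=C(\C)CCC=C(C)C)C(=O)OC)c1OCOC
F2 | step 8 | racemic (4E)-2-(methoxycarbonyl)-2,5,9-trimethyldeca-4,8-dienoic acid | COC(=O)C(C)(C/C=C(\C)CCC=C(C)C)C(O)=O
F3 | step 8 | 1-phenylethylammonium (2S,4E)-2-(methoxycarbonyl)-2,5,9-trimethyldeca-4,8-dienoate (the amine, a single enantiomer, is drawn without its configuration) | COC(=O)[C@@](C)(C/C=C(\C)CCC=C(C)C)C([O-])=O.CC([NH3+])c1ccccc1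
F0 | step 2 | none | none
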